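**Retrosynthetic overview**

1. Daucane numbering is used: C1 = quaternary ring-fusion carbon (CH3-15), C4 = carbinol carbon with isopropyl, C5 = ring-fusion CH, C6 = CH–OBz, C7=C8 (CH3-14), C9 = C=O, C10 = CH–OH; β = face of CH3-15. The endgame from bicyclic 6,9-diketone 15 is hydroxyl-directed reduction at C6, benzoylation, C8 methylenation/isomerisation and O-debenzylation.
2. Key disconnection: C9–C10 and C1–C5, made together by an intramolecular de Mayo reaction of monocyclic 13 ([2+2] photocycloaddition, then scission of the temporary C5–C9 bond). The cyclopentane closes first (5-exo); the cycloheptane appears by two-carbon expansion of the cyclopentenone.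
3. Enabling feature: in the seven-membered ring C6–O and C9=O are 1,4-related through C7–C8 and 1,5-related through C5–C1–C10. C5–C6–C7–C8–C9 is therefore a latent cyclopentane-1,3-dione whose C5–C9 bond accepts the C1=C10 enol ether. The tertiary 4-OH, β to C6, steers the photocycloaddition by hydrogen bonding and later delivers hydride to C6.
4. 13 comes from (S)-terpinen-4-ol. Ozonolysis opens the cyclohexene and keeps the C4 stereocentre; the aldehyde end is extended and closed to the dione enol ether (first ring, later opened); the methyl-ketone end becomes the benzyl enol ether.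

Key step: step 8

Remark: (S)-(+)-terpinen-4-ol (1) is taken as a catalogue compound of high enantiomeric purity; a scalemic lot would have to be upgraded before use.

**Route**

Step 1
Reactants: 1 (S)-(+)-terpinen-4-ol, (1S)-4-methyl-1-(propan-2-yl)cyclohex-3-en-1-ol
Product: 2 (3S)-3-hydroxy-6-oxo-3-(propan-2-yl)heptanal
Conditions: O3, CH2Cl2, −78 °C; then Me2S, −78 → 23 °C
Reagents that add atoms: ozone, [O-][O+]=O
Why: Ozonolysis with reductive work-up should cleave the ring C=C of the cheap monoterpene to the methyl ketone and the aldehyde without touching the tertiary carbinol stereocentre (future C4); the crude keto aldehyde is used directly.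

Step 2
Reactants: 2 (3S)-3-hydroxy-6-oxo-3-(propan-2-yl)heptanal; 3 methyl acrylate
Product: 4 methyl (6S)-6-hydroxy-4,9-dioxo-6-(propan-2-yl)decanoate
Conditions: 3 (2 equiv), (n-Bu4N)4[W10O32] (2 mol %), MeCN, 390 nm LED, 23 °C
Reagents that add atoms: none
Why: Decatungstate-photocatalysed hydroacylation (hydrogen abstraction from the formyl C–H, Giese addition of the acyl radical to the acrylate, back hydrogen transfer) should give the γ-keto ester under neutral conditions that spare the β-hydroxy aldehyde and the methyl ketone; no stereocentre is formed.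

Step 3
Reactants: 4 methyl (6S)-6-hydroxy-4,9-dioxo-6-(propan-2-yl)decanoate
Product: 5 methyl 5-[(2S)-5-methoxy-5-methyl-2-(propan-2-yl)oxolan-2-yl]-4-oxopentanoate (both epimers at the ketal carbon)
Conditions: MeOH, PPTS (cat.), 3 Å MS, 23 °C
Reagents that add atoms: methanol, CO
Why: Acid-catalysed ketalisation of the five-membered hemiketal of the γ-hydroxy methyl ketone should mask the methyl ketone and the tertiary hydroxyl at once, so that no alkoxide can trigger retro-aldol cleavage in step 4.

Step 4
Reactants: 5 methyl 5-[(2S)-5-methoxy-5-methyl-2-(propan-2-yl)oxolan-2-yl]-4-oxopentanoate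
Product: 7 3-methoxy-2-[(2R)-5-methoxy-5-methyl-2-(propan-2-yl)oxolan-2-yl]cyclopent-2-en-1-one, via potassium dione enolate 6 (not isolated)
Conditions: t-BuOK (1.2 equiv), THF, 0 → 23 °C; then Me2SO4, 0 → 23 °C
Reagents that add atoms: dimethyl sulfate, COS(=O)(=O)OC
Why: Intramolecular Claisen (Dieckmann-type) condensation through the only ketone enolate that can close a five-membered ring should give the 2-substituted cyclopentane-1,3-dione as its stable enolate, and O-methylation of this symmetric enolate (C-alkylation blocked by the neopentyl position) gives a single vinylogous ester without liberating the sensitive free dione.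

Step 5
Reactants: 7 3-methoxy-2-[(2R)-5-methoxy-5-methyl-2-(propan-2-yl)oxolan-2-yl]cyclopent-2-en-1-one
Product: 8 2-[(3R)-3-hydroxy-2-methyl-6-oxoheptan-3-yl]-3-methoxycyclopent-2-en-1-one
Conditions: PPTS (cat.), acetone/H2O (9:1), 23 °C
Reagents that add atoms: water, O
Why: Acid-catalysed hydrolysis of the mixed cyclic ketal (through the endocyclic oxocarbenium ion) should be far faster than hydrolysis of the vinylogous methyl ester and returns the methyl ketone and the tertiary alcohol.

Step 6
Reactants: 9 benzyl chloromethyl ether; 10 triphenylphosphine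
Product: 11 (benzyloxymethyl)triphenylphosphonium chloride
Conditions: toluene, 60 °C
Reagents that add atoms: none
Why: SN2 quaternisation of the phosphine by the reactive α-chloro ether should give the Wittig salt.

Step 7
Reactants: 8 2-[(3R)-3-hydroxy-2-methyl-6-oxoheptan-3-yl]-3-methoxycyclopent-2-en-1-one; 11 (benzyloxymethyl)triphenylphosphonium chloride
Product: 13 2-[(3R)-7-(benzyloxy)-3-hydroxy-2,6-dimethylhept-6-en-3-yl]-3-methoxycyclopent-2-en-1-one (E/Z mixture), via phosphorus ylide 12 (not isolated)
Conditions: 11 (3 equiv), KHMDS (3 equiv), THF, 0 °C; then 8, 0 → 23 °C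
Reagents that add atoms: none
Why: Wittig alkoxymethylenation should convert only the methyl ketone (the vinylogous ester carbonyl is inert, one equivalent of ylide merely deprotonates the hydroxyl), and the E/Z mixture is used as such because the key step is stereoconvergent in the enol ether geometry.

Step 8
Reactants: 13 2-[(3R)-7-(benzyloxy)-3-hydroxy-2,6-dimethylhept-6-en-3-yl]-3-methoxycyclopent-2-en-1-one (E/Z mixture)
Product: 15 10β-(benzyloxy)-4β-hydroxy-14-nor-5α-daucane-6,9-dione (trans-fused bicyclo[5.3.0]decane), via tricyclic photoadduct 14 (not isolated)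
Conditions: hν (350 nm, Pyrex), degassed hexane/CH2Cl2 (9:1, 5 mM), 0 °C; then 1 M HCl, THF, 23 °C
Reagents that add atoms: water, O
Why: Excitation of the 3-methoxyenone gives its triplet, whose α-carbon (C5) attacks C1 of the tethered enol ether (5-exo-trig, rule of five); the 1,4-biradical then collapses between C9 and C10 to the cis-fused cyclobutane 14, and aqueous acid opens the strained donor–acceptor bond C5–C9 (push from C9–OMe, pull from the C6 carbonyl; retro-aldol-type fragmentation) and hydrolyses the oxocarbenium ion to the C9 ketone. The closest known reaction is the intramolecular de Mayo reaction of cyclic 1,3-dione enol derivatives, a known entry to hydroazulenes. The cyclopentane is closed directly by the 5-exo radical step, whereas the cycloheptane arises by two-carbon ring expansion of the cyclopentenone (four-ring closure, then C5–C9 scission). C1 is set by the C4 carbinol, because in the non-polar medium the 4-OH is hydrogen-bonded to the C6 carbonyl (the best acceptor), which fixes the rotamer about C4–C5 and sends the tether over the enone face that leaves OH cis and isopropyl trans to C6; C10 is set in the biradical closure, where the benzyloxy group should take the exo position trans to the C9 methoxy group and cis to CH3-15 whatever the geometry of 13. C5 is re-made by protonation of the C6 enol and should equilibrate in the acid to the trans ring fusion, in which the C6 carbonyl is trans to the isopropyl group and hydrogen-bonded to 4-OH. The step needs straight rather than crossed regiochemistry, secured by the three-atom tether on the enone α-carbon, and scission of C5–C9 only, secured by the donor–acceptor substitution of that bond alone.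

Step 9
Reactants: 15 10β-(benzyloxy)-4β-hydroxy-14-nor-5α-daucane-6,9-dione
Product: 16 10β-(benzyloxy)-4β,6α-dihydroxy-14-nor-5α-daucan-9-one
Conditions: Me4NBH(OAc)3, MeCN/AcOH (1:1), −30 → 0 °C
Reagents that add atoms: none
Why: Evans–Saksena hydroxyl-directed reduction should deliver hydride from boron bound to the 4β-oxygen through a chair-like six-membered transition state to the C6 face anti to H-5, giving the 6α-alcohol (1,3-anti diol), while the C9 ketone has no free hydroxyl in reach and is not reduced.

Step 10
Reactants: 16 10β-(benzyloxy)-4β,6α-dihydroxy-14-nor-5α-daucan-9-one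
Product: 17 10β-(benzyloxy)-4β-hydroxy-9-oxo-14-nor-5α-daucan-6α-yl benzoate
Conditions: BzCl, DMAP (cat.), pyridine, CH2Cl2, 0 → 23 °C
Reagents that add atoms: benzoyl chloride, O=C(Cl)c1ccccc1
Why: Nucleophile-catalysed acylation should select the secondary 6α-hydroxyl; the tertiary 4-hydroxyl does not react.

Step 11
Reactants: 17 10β-(benzyloxy)-4β-hydroxy-9-oxo-14-nor-5α-daucan-6α-yl benzoate
Product: 18 10β-(benzyloxy)-4β-hydroxy-9-oxo-5α-dauc-8(14)-en-6α-yl benzoate
Conditions: (CH2O)n, i-Pr2NH·TFA (1 equiv), TFA (cat.), THF, 65 °C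
Reagents that add atoms: formaldehyde (from paraformaldehyde), C=O
Why: Mannich-type α-methylenation (aminomethylation and elimination in one pot) can occur only at C8, the sole α-carbon of the C9 ketone with two hydrogens, and installs C14.

Step 12
Reactants: 18 10β-(benzyloxy)-4β-hydroxy-9-oxo-5α-dauc-8(14)-en-6α-yl benzoate
Product: 19 10β-(benzyloxy)-4β-hydroxy-9-oxo-5α-dauc-7-en-6α-yl benzoate
Conditions: RhCl3·3H2O (5 mol %), EtOH, 70 °C
Reagents that add atoms: none
Why: Rhodium-hydride-catalysed exo-to-endo alkene isomerisation should move the double bond to the more substituted, thermodynamically preferred conjugated C7=C8 position; no stereocentre is touched.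

Step 13
Reactants: 19 10β-(benzyloxy)-4β-hydroxy-9-oxo-5α-dauc-7-en-6α-yl benzoate
Product: 20 4β,10β-dihydroxy-9-oxo-5α-dauc-7-en-6α-yl benzoate, the target
Conditions: BCl3, pentamethylbenzene, CH2Cl2, −78 °C
Reagents that add atoms: none
Why: Lewis-acid cleavage of the benzyl ether with a cation scavenger, assisted by chelation of boron between the C9 carbonyl and the C10 ether oxygen, should spare the benzoate, the enone and the tertiary alcohol.

**Compound list**

1 | (S)-(+)-terpinen-4-ol, (1S)-4-methyl-1-(propan-2-yl)cyclohex-3-en-1-ol | CC1=CC[C@](O)(C(C)C)CC1 | starting material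
2 | (3S)-3-hydroxy-6-oxo-3-(propan-2-yl)heptanal | O=CC[C@](O)(C(C)C)CCC(C)=O | intermediate
3 | methyl acrylate | C=CC(=O)OC | starting material
4 | methyl (6S)-6-hydroxy-4,9-dioxo-6-(propan-2-yl)decanoate | COC(=O)CCC(=O)C[C@](O)(C(C)C)CCC(C)=O | intermediate
5 | methyl 5-[(2S)-5-methoxy-5-methyl-2-(propan-2-yl)oxolan-2-yl]-4-oxopentanoate (both epimers at the ketal carbon) | COC(=O)CCC(=O)C[C@]1(C(C)C)CCC(C)(OC)O1 | intermediate
6 | potassium 2-[(2R)-5-methoxy-5-methyl-2-(propan-2-yl)oxolan-2-yl]-3-oxocyclopent-1-en-1-olate | [K+].[O-]C1=C(C(=O)CC1)[C@]2(C(C)C)CCC(C)(OC)O2 | intermediate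
7 | 3-methoxy-2-[(2R)-5-methoxy-5-methyl-2-(propan-2-yl)oxolan-2-yl]cyclopent-2-en-1-one | COC1=C(C(=O)CC1)[C@]2(C(C)C)CCC(C)(OC)O2 | intermediate
8 | 2-[(3R)-3-hydroxy-2-methyl-6-oxoheptan-3-yl]-3-methoxycyclopent-2-en-1-one | COC1=C(C(=O)CC1)[C@](O)(C(C)C)CCC(C)=O | intermediate
9 | benzyl chloromethyl ether | ClCOCc1ccccc1 | starting material
10 | triphenylphosphine | c1ccc(cc1)P(c1ccccc1)c1ccccc1 | starting material
11 | (benzyloxymethyl)triphenylphosphonium chloride | [Cl-].c1ccc(cc1)[P+](COCc1ccccc1)(c1ccccc1)c1ccccc1 | intermediate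
12 | [(benzyloxy)methylidene]triphenylphosphorane | C(OCc1ccccc1)=P(c1ccccc1)(c1ccccc1)c1ccccc1 | intermediate
13 | 2-[(3R)-7-(benzyloxy)-3-hydroxy-2,6-dimethylhept-6-en-3-yl]-3-methoxycyclopent-2-en-1-one (E/Z mixture) | COC1=C(C(=O)CC1)[C@](O)(C(C)C)CCC(C)=COCc1ccccc1 | intermediate
14 | 6-(benzyloxy)-2-hydroxy-7-methoxy-5-methyl-2-(propan-2-yl)tricyclo[5.3.0.0(1,5)]decan-10-one; cyclobutane cis-fused to both five-membered rings, 6-OBn trans to 7-OMe and cis to 5-CH3, 2-OH cis to C10 | C1CC(=O)[C@]23[C@](C)(CC[C@@]2(O)C(C)C)[C@@H](OCc2ccccc2)[C@@]13OC | intermediate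
15 | 10β-(benzyloxy)-4β-hydroxy-14-nor-5α-daucane-6,9-dione (trans-fused) | C1CC(=O)[C@@H]2[C@](C)(CC[C@@]2(O)C(C)C)[C@@H](OCc2ccccc2)C1=O | intermediate
16 | 10β-(benzyloxy)-4β,6α-dihydroxy-14-nor-5α-daucan-9-one | C1C[C@H](O)[C@@H]2[C@](C)(CC[C@@]2(O)C(C)C)[C@@H](OCc2ccccc2)C1=O | intermediate
17 | 10β-(benzyloxy)-4β-hydroxy-9-oxo-14-nor-5α-daucan-6α-yl benzoate | C1C[C@H](OC(=O)c2ccccc2)[C@@H]2[C@](C)(CC[C@@]2(O)C(C)C)[C@@H](OCc2ccccc2)C1=O | intermediate
18 | 10β-(benzyloxy)-4β-hydroxy-9-oxo-5α-dauc-8(14)-en-6α-yl benzoate | C=C1C[C@H](OC(=O)c2ccccc2)[C@@H]2[C@](C)(CC[C@@]2(O)C(C)C)[C@@H](OCc2ccccc2)C1=O | intermediate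
19 | 10β-(benzyloxy)-4β-hydroxy-9-oxo-5α-dauc-7-en-6α-yl benzoate | CC1=C[C@H](OC(=O)c2ccccc2)[C@@H]2[C@](C)(CC[C@@]2(O)C(C)C)[C@@H](OCc2ccccc2)C1=O | intermediate
20 | 4β,10β-dihydroxy-9-oxo-5α-dauc-7-en-6α-yl benzoate, (1R,3aS,4R,8S,8aS)-1,4-dihydroxy-3a,6-dimethyl-5-oxo-1-(propan-2-yl)-1,2,3,3a,4,5,8,8a-octahydroazulen-8-yl benzoate | CC1=C[C@H](OC(=O)c2ccccc2)[C@@H]2[C@](C)(CC[C@@]2(O)C(C)C)[C@@H](O)C1=O | target

**Step count and risks**

Total step count: 13. Longest linear sequence: 12 steps (steps 1–5 and 7–13); step 6 is a one-step side branch.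

The three steps most likely to fail:

1. Step 8. The alkene may add to the other enone face if the hydroxyl–carbonyl hydrogen bond does not hold the rotamer. The aqueous acid that opens the photoadduct may also dehydrate the tertiary β-hydroxy ketone or epimerise C10 before the ring fusion has equilibrated. The fallback changes how the cyclobutane is opened: oxidative unmasking under neutral conditions instead of acid. It sets out from 5: the Claisen cyclisation is run as in step 4 but the enolate is trapped with 4-methoxybenzyl chloride to give the 4-methoxybenzyl vinylogous ester F1. Ketal hydrolysis (PPTS, acetone/H2O) gives the hydroxy ketone F2, and Wittig reaction with ylide 12 gives the photosubstrate F3. Irradiation as in step 8 gives the PMB-protected photoadduct F4. DDQ in CH2Cl2/pH 7 buffer removes the PMB group, and the free cyclobutanol F5 opens by spontaneous retro-aldol reaction. After equilibration of the ring fusion with a trace of DBU the route is rejoined at 15.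

2. Step 4. β-Elimination from the potassium ketone enolate (opening of the oxolane) or intermolecular condensation may outrun the hindered five-membered ring closure. The fallback replaces the strong-base Claisen condensation by C-acylation under soft enolisation. It sets out from 5: saponification (LiOH, THF/H2O) gives the keto acid F6, which is converted with benzotriazole and EDC into the N-acylbenzotriazole F7. MgBr2·OEt2 and i-Pr2NEt in CH2Cl2 at 0 °C should effect intramolecular acylation of the ketone to the bromomagnesium dione enolate F8, which is O-methylated in the same flask with dimethyl sulfate. The route is rejoined at 7.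

3. Step 2. Hydrogen abstraction at other C–H bonds and self-condensation of the sensitive keto aldehyde may compete with trapping of the acyl radical and leave conversion low. The fallback uses polar acyl-anion chemistry instead of radical chemistry. It sets out from 2: a thiazolium-catalysed Stetter reaction with 3 (3-benzyl-5-(2-hydroxyethyl)-4-methylthiazolium chloride, Et3N, dioxane, 70 °C) should give 4 directly, where the route is rejoined; it makes no compound outside the list (F0).

**Further compounds**

F1 | step 8 | 3-[(4-methoxyphenyl)methoxy]-2-[(2R)-5-methoxy-5-methyl-2-(propan-2-yl)oxolan-2-yl]cyclopent-2-en-1-one | COc1ccc(COC2=C(C(=O)CC2)[C@]3(C(C)C)CCC(C)(OC)O3)cc1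
F2 | step 8 | 2-[(3R)-3-hydroxy-2-methyl-6-oxoheptan-3-yl]-3-[(4-methoxyphenyl)methoxy]cyclopent-2-en-1-one | COc1ccc(COC2=C(C(=O)CC2)[C@](O)(C(C)C)CCC(C)=O)cc1
F3 | step 8 | 2-[(3R)-7-(benzyloxy)-3-hydroxy-2,6-dimethylhept-6-en-3-yl]-3-[(4-methoxyphenyl)methoxy]cyclopent-2-en-1-one (E/Z mixture) | COc1ccc(COC2=C(C(=O)CC2)[C@](O)(C(C)C)CCC(C)=COCc2ccccc2)cc1
F4 | step 8 | 6-(benzyloxy)-2-hydroxy-7-[(4-methoxyphenyl)methoxy]-5-methyl-2-(propan-2-yl)tricyclo[5.3.0.0(1,5)]decan-10-one (configuration as in 14) | C1CC(=O)[C@]23[C@](C)(CC[C@@]2(O)C(C)C)[C@@H](OCc2ccccc2)[C@@]13OCc1ccc(OC)cc1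
F5 | step 8 | 6-(benzyloxy)-2,7-dihydroxy-5-methyl-2-(propan-2-yl)tricyclo[5.3.0.0(1,5)]decan-10-one (configuration as in 14) | C1CC(=O)[C@]23[C@](C)(CC[C@@]2(O)C(C)C)[C@@H](OCc2ccccc2)[C@@]13O
F6 | step 4 | 5-[(2S)-5-methoxy-5-methyl-2-(propan-2-yl)oxolan-2-yl]-4-oxopentanoic acid | OC(=O)CCC(=O)C[C@]1(C(C)C)CCC(C)(OC)O1
F7 | step 4 | 1-(1H-benzotriazol-1-yl)-5-[(2S)-5-methoxy-5-methyl-2-(propan-2-yl)oxolan-2-yl]pentane-1,4-dione | O=C(CCC(=O)C[C@]1(C(C)C)CCC(C)(OC)O1)n1nnc2ccccc12
F8 | step 4 | bromomagnesium 2-[(2R)-5-methoxy-5-methyl-2-(propan-2-yl)oxolan-2-yl]-3-oxocyclopent-1-en-1-olate | [Mg+2].[Br-].[O-]C1=C(C(=O)CC1)[C@]2(C(C)C)CCC(C)(OC)O2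
F0 | step 2 | none | none
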